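All runs were generated by integration on assumed constants, and the scatter is random.

The delta run cannot be one step from substrate to target: by 90.0 min the substrate reading had fallen to 48%, yet target, counted with its product in the second phase, read 5%.

| flask | substrate | reagent in the second phase | remark | time | volume of the second phase over the first |
|---|---|---|---|---|---|
| delta | 1.7 M | 1.98 M | run made earlier |  |  |
| flask | 1.1 M | 1.98 M |  | 15 h | 2.0 |

delta run (percent of the substrate charged)

| time / min | target / % | substrate / % |
|---|---|---|
| 8.00 | 3 | 93 |
| 15.0 | 2 | 92 |
| 40.0 | 3 | 65 |
| 90.0 | 5 | 48 |

(scatter of a reading: 2 percentage points)

1. the target and product in the second phase together standing at 15 h, as a percentage of the substrate charged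
2. part of the substrate charged that has reacted at 15 h

- target is meant together with its product in the second phase
- in the second phase: reagent in the second phase, product in the second phase; everything else is in the first
- charges count per volume of the first phase; a concentration in a rate is the amount of a species over the volume of its own phase; every rate counts per litre of the first phase
- the earlier runs hold the two phases in the same ratio of volumes as the flask asked about

Take the main step by itself, substrate and reagent to target. It asks for a target reading equal to the substrate lost in the delta run, 52.0%.

Add one process, a side route taking a fixed share of the substrate. The share found as target (the selectivity) then reads

  9.62%

But that share does not hold still. Between 15.0 min and 90.0 min the lost substrate grew from 8.00% to 52.0%, while target moved by 3 percentage points against a scatter of 2 points.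

So add the rest: we take target to be consumed about as fast as it forms, by a loss tied to substrate. We then carry a concentration instead of a share. With the same reagent charge and phase ratio, the concentration of target per litre of the first phase, the standing target, is

  [target] = 0.0850 M

  flask: 7.73% of its charge, give or take 3.1 points

A loss running without substrate is where control changes hands; with this scatter we cannot tell from the delta readings whether one is there, so we leave it out of this reckoning. We expect high conversion because 15 h is ten times the 90.0 min in which about half of the delta substrate reacted.

The forecast gave 14% of target, above our figure, and 97% reacted, noting that “a slow intermediate could feed more target later”.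

The flask gives 8.58% of target, with 95.1% reacted.

    substrate + target → side product (k = 0.00120 M⁻¹ s⁻¹)
    reagent in the reaction phase ⇌ reagent in the second phase, rate k2*([reagent in the reaction phase] - [reagent in the second phase]/K2) per volume of the first phase (partition coefficient = 3.10, kL = 0.0230 s⁻¹)
    target → decomposed product (k = 5.40 × 10⁻⁴ s⁻¹)
    substrate + reagent in the reaction phase ⇌ target (K = 0.400 M⁻¹, k = 6.90 × 10⁻⁴ M⁻¹ s⁻¹)
    target ⇌ product in the second phase, rate k5*([target] - [product in the second phase]/K5) per volume of the first phase (partition coefficient = 9.00, kL = 2.50 × 10⁻⁴ s⁻¹)

That is 0.0944 M per litre of the first phase, against the standing target of 0.0850 M, a gap smaller than the 0.0340 M scatter of that reading. In the flask, with concentrations as charged, the half-life of reaction-phase target against substrate, 0.15 h, is shorter than its 0.36 h against decomposition.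

In a neighbour flask, like this one but charged with 0.28 M of substrate, the standing target gives 30.4%. The computed 14.9% is half of that, and this neighbour lies below the 0.556 M at which side product and decomposed product hold the same: decomposed product stands at 51.8%, more than side product at 27.6%.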